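Structural features

The target is a flavonol: a benzo-fused 4-pyranone (ring A fused to ring C through C4a and C8a) with a 4-methoxyphenyl ring B on C2 through the C2–C1′ bond and a hydroxyl on C3. Ring A has no C–H: C5 carries a free hydroxyl, C6, C7 and C8 carry methoxy groups and C8a carries the ring oxygen O1, so five oxygen atoms sit on adjacent carbons. The molecule is planar and has no stereocentre, so any sp3 centre made on the way (C2, and C3/C4 next to it in transient intermediates) must be erased again. The fragile parts are the 3-hydroxy-4-pyranone enol (cleaved by strong oxidants and hot alkali), the very electron-rich ring A (easily oxidised to quinones) and the aryl methyl ethers, of which exactly one must end as a free phenol. The real difficulty is twofold: building the fully oxygenated ring A with the right pattern, and reaching the C3 hydroxyl / C4 carbonyl oxidation level with only O5 unmasked. The C5 oxygen is peri to the C4 carbonyl, which gives a chelation handle for a selective late demethylation. The key step exploits the position of C3, an oxygen-bearing carbon lying between C2 (bonded to O1 and ring B) and C4 (bonded to C4a of ring A). This is the pattern of the nitro-bearing α-carbon of a β-nitrostyrene whose β-carbon becomes C2, joined to a ring A salicylaldehyde whose phenol oxygen becomes O1 and whose formyl carbon becomes C4.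

Logic of the disconnections

11 to 10: the O–H at C5 of 11 is traced back to an O–CH3 bond. The cut is made there because O5 is the only ether oxygen that can chelate a Lewis acid together with the C4 carbonyl, so it can be addressed last. The gain is a uniformly methylated ring A, with no oxygen to differentiate earlier. The forward step must remove one methyl group out of five and spare the neighbouring C6 ether.

10 to 7: the C3–O bond and the C4=O bond of 10 are removed and C3 is given a nitro group, which leads to 7 by way of 9 and 8. The reason is that a nitroalkene is a latent α-hydroxy ketone: a nucleophilic oxidant brings oxygen to both alkene carbons and nitrogen leaves as nitrite. The gain is a ring C at the 2H-chromene level, which an annulation can reach. The forward step must epoxidise an electron-poor alkene without harming ring A and must end at the aromatic pyranone, which also removes the C2 stereocentre.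

7 to 4 and 5: the O1–C2 bond and the C3=C4 bond of 7 are cut, the latter through the C3–C4 single bond of 6. The cut follows the natural polarity: O1 is a phenoxide, C2 the electrophilic β-carbon of a nitroalkene, C3 a nitronate carbon and C4 a formyl carbon. The gain is the loss of ring C, leaving two stable benzene derivatives of similar size. The forward step needs the phenoxide of 4 to add to the donor-substituted 5, the doubly ortho-substituted formyl group to accept the nitronate, and loss of water to pull the equilibria forward.

4 to 3: the aryl C3–OCH3 bond of 4 is cut to a C–Br bond. The last oxygen of ring A is thus introduced at a carbon that can be halogenated without ambiguity. The gain is a tetraoxygenated ring in place of a pentaoxygenated one. The forward step must achieve a copper-mediated C–O coupling on a hindered, electron-rich bromide bearing a free phenol and an aldehyde, without reductive loss of bromine.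

3 to 2: the C3–Br bond is cut. C3 is the only ring C–H of 2 and all substituents direct an electrophile to it. The gain is removal of the halogen handle. The forward step must stop at substitution and avoid oxidising the para-methoxyphenol unit.

2 to 1: the aryl–CHO bond is cut. The two ortho positions of 1 are equivalent and the para position is blocked, so ortho-formylation can give only one aldehyde. The gain is a symmetrical commercial phenol. The forward step must deliver the formyl group to a carbon flanked by hydroxyl and methoxy.

Other disconnections considered

Alternative 1: This plan cuts ring A itself, at C8–C8a and at C4a–C5, and traces C5–C8 to a squaric acid diester joined to a pyranone. In the forward key step, heating the racemic 4-hydroxycyclobutenone A1 would open the four-membered ring (4π) to a vinylketene, which would close (6π) onto the pyranone C–H carbon and tautomerise to the hydroquinone A2.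
- In its favour: the hexasubstituted ring A is assembled in one operation with its oxygen pattern built in. The two hydroxyls of A2 are differentiated by nature, O5 being hydrogen-bonded to the C4 carbonyl and O8 free, so 8-O-methylation and hydrogenolysis of the benzyl ether (H2, Pd/C) would finish the synthesis without any selective demethylation. On that point it is better than the chosen plan.
- Against it: A1 requires a 3-benzyloxy-2-aryl-4-pyranone metalated regioselectively next to the carbonyl and added once to the squarate. That pyranone is a multi-step target of its own, and 4-pyranones tend to suffer conjugate addition and ring opening with organolithium reagents. A2 is an air-sensitive hydroquinone.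
- Comparison: regiochemical certainty is equal, both being cascades with fixed connectivity. The chosen plan is clearly shorter, because it buys ring A already oxygenated and makes ring C from two stable partners.

Alternative 2: This plan cuts C4a–C4, C4–C3 and O1–C2. In the forward key step the iodophenol A3, the alkyne A4 and one carbonyl unit would combine in a carbonylative Sonogashira coupling (PdCl2(PPh3)2, amine, CO atmosphere); 6-endo-dig addition of the phenol oxygen to the ynone would then give the flavone A5.
- In its favour: it is catalytic and convergent, it forms no stereocentre, and ring C arrives directly at the aromatic oxidation level at C2 and C4. On that point it is better than the chosen plan, which must dehydrogenate.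
- Against it: A5 has no oxygen at C3, so a separate C3 hydroxylation (dioxirane epoxidation or C3 metalation, borylation and oxidation) would be needed to reach 10 before step 6. A3 is an electron-rich iodide flanked by hydroxyl and methoxy, so oxidative addition to zerovalent palladium should be slow. Direct, non-carbonylative coupling and 5-exo closure to an aurone would compete.
- Comparison: the end game (step 6) and the approximate step count are equal, since A3 would need about three steps from 1. The chosen plan is stronger in mechanism, because the nitro group marks C3 for oxygen from the outset instead of relying on late oxidation of an unactivated C3–H.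

Alternative 3: This plan cuts only C3–C4, with O1–C2 already in place as an ether. In the forward key step SmI2 would reduce the aromatic aldehyde of the racemic dialdehyde A6 to a ketyl, which would add to the tethered aliphatic aldehyde and close ring C as the cis-diol A7.
- In its favour: both the C3 and C4 oxygens are present from the start, the conditions are neutral and mild, and neither a nitro compound nor a peroxide is needed. On mildness it is better, and on ring A supply it is equal, since A6 would be made from 4.
- Against it: A6 contains an enolisable α-aryl-α-aryloxy acetaldehyde, prone to enolisation, β-elimination of the phenoxide and self-aldol reaction. Its preparation from 4 would need an O-alkylation plus a redox adjustment in the presence of the aromatic aldehyde, several steps where the chosen cascade uses one. The three stereocentres of A7 are made only to be destroyed. The four-electron oxidation of A7 to 10 risks glycol C–C cleavage of an electron-rich benzylic diol, and step 6 is still required.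
- Comparison: the chosen plan forms both ring bonds in one step from two stable partners and is shorter and more redox-economical.

Key step: step 4

Assumption: 1 and 5 (pure E isomer) are treated as catalogue chemicals; racemic material is carried through steps 4 and 5 because its only stereocentre is destroyed before the end.

Step 1
Reactants: 1 3,4,5-trimethoxyphenol
Product: 2 2-hydroxy-4,5,6-trimethoxybenzaldehyde
Conditions: MgCl2, Et3N, (CH2O)n, MeCN, reflux; then 1 M HCl
Reagents that add atoms: paraformaldehyde (as formaldehyde), C=O
Why: Casnati–Skattebøl ortho-formylation: the magnesium phenoxide of 1 delivers formaldehyde to the ortho carbon through a chelate and a second formaldehyde oxidises the benzylic alkoxide by hydride transfer; the two ortho positions are equivalent and the para position is blocked, so a single aldehyde should form.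

Step 2
Reactants: 2 2-hydroxy-4,5,6-trimethoxybenzaldehyde
Product: 3 3-bromo-2-hydroxy-4,5,6-trimethoxybenzaldehyde
Conditions: NBS (1.0 equiv), MeCN, 0 °C, dark
Reagents that add atoms: N-bromosuccinimide, O=C1CCC(=O)N1Br
Why: Electrophilic aromatic bromination; C3 is the only ring C–H of 2 and is activated by the ortho hydroxyl, the ortho methoxy and the para methoxy group, so one equivalent at low temperature should substitute there and leave the aldehyde alone.

Step 3
Reactants: 3 3-bromo-2-hydroxy-4,5,6-trimethoxybenzaldehyde
Product: 4 2-hydroxy-3,4,5,6-tetramethoxybenzaldehyde
Conditions: NaOMe (5 equiv), CuBr (0.3 equiv), DMF–MeOH, 110 °C, N2; then 1 M HCl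
Reagents that add atoms: sodium methoxide, C[O-].[Na+]
Why: Ullmann-type methoxylation of an aryl bromide with a monovalent copper catalyst; 3 reacts as its sodium phenoxide, whose conjugation with the formyl group shields the aldehyde from methoxide, a well-established situation for ortho-bromophenol aldehydes.

Step 4
Reactants: 4 2-hydroxy-3,4,5,6-tetramethoxybenzaldehyde; 5 (E)-1-methoxy-4-(2-nitroethenyl)benzene
Product: 7 rac-5,6,7,8-tetramethoxy-2-(4-methoxyphenyl)-3-nitro-2H-chromene, via nitro-aldol adduct 6 (not isolated)
Conditions: DABCO (0.5 equiv), 5 (1.5 equiv), MeCN (1 M), 4 Å MS, 60 °C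
Reagents that add atoms: none
Why: DABCO deprotonates the phenol of 4 and the phenoxide adds to the benzylic β-carbon of 5 (oxa-Michael addition), forming O1–C2 and a nitronate. The nitronate carbon then attacks the neighbouring formyl group in an intramolecular Henry reaction, which forms C3–C4 and closes ring C in a 6-exo-trig mode to give 6. E1cB loss of water through the nitronate gives the conjugated nitroalkene 7. The closest known reaction type is the amine-catalysed oxa-Michael–Henry–dehydration cascade of salicylaldehydes with β-nitrostyrenes to 2-aryl-3-nitro-2H-chromenes. The one new stereocentre, C2, is formed without a controlling element, so 7 is racemic; this is acceptable because C2 becomes sp2 in step 5, and the C3 and C4 centres of 6 vanish on dehydration. The selectivity needed is regiochemical and is secured by polarity: 4 has one phenoxide oxygen and one carbonyl, and 5 is electrophilic only at its β-carbon and nucleophilic only at its α-carbon after the addition. The oxa-Michael step is reversible, so high concentration, mild heating and removal of water are chosen to drive the less electrophilic, methoxy-substituted partners through the irreversible dehydration.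

Step 5
Reactants: 7 rac-5,6,7,8-tetramethoxy-2-(4-methoxyphenyl)-3-nitro-2H-chromene
Product: 10 3-hydroxy-5,6,7,8-tetramethoxy-2-(4-methoxyphenyl)-4H-chromen-4-one, via nitro epoxide 8 (not isolated), via ketol 9 (not isolated)
Conditions: 30% aq. H2O2 (5 equiv), 2 M NaOH, MeOH–THF, 0 °C to rt, open flask; then Na2S2O3, aq. NH4Cl
Reagents that add atoms: hydrogen peroxide, OO; water (hydroxide of the aqueous NaOH), O
Why: Weitz–Scheffer-type nucleophilic epoxidation of the nitroalkene, with hydroperoxide attacking C4 anti to the C2 aryl group, should give 8; hydroxide opens 8 at benzylic C4 and the C3 alkoxide expels nitrite to give ketol 9. The enediolate of 9 is then dehydrogenated by peroxide or air, as in the last stage of an Algar–Flynn–Oyamada reaction, to the aromatic 3-hydroxy-4-pyranone 10, which erases the C2 stereocentre; the near-neutral work-up avoids nitrous acid.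

Step 6
Reactants: 10 3-hydroxy-5,6,7,8-tetramethoxy-2-(4-methoxyphenyl)-4H-chromen-4-one
Product: 11 3,5-dihydroxy-6,7,8-trimethoxy-2-(4-methoxyphenyl)-4H-chromen-4-one (3,5-dihydroxy-6,7,8,4′-tetramethoxyflavone)
Conditions: BCl3 (3 equiv, 1 M in CH2Cl2), CH2Cl2, −78 to 0 °C; then 1 M HCl
Reagents that add atoms: none
Why: Chelation-directed Lewis acid ether cleavage: boron held between the C4 carbonyl oxygen and O5 forms a six-membered chelate and chloride removes only that methyl group as CH3Cl. The 3-hydroxyl merely consumes one equivalent as a borate, and the ethers at C6, C7, C8 and C4′ have no neighbouring carbonyl; aqueous acid then frees both hydroxyls.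

Compound list

1 | 3,4,5-trimethoxyphenol | COc1cc(O)cc(OC)c1OC | starting material
2 | 2-hydroxy-4,5,6-trimethoxybenzaldehyde | COc1cc(O)c(C=O)c(OC)c1OC | intermediate
3 | 3-bromo-2-hydroxy-4,5,6-trimethoxybenzaldehyde | COc1c(Br)c(O)c(C=O)c(OC)c1OC | intermediate
4 | 2-hydroxy-3,4,5,6-tetramethoxybenzaldehyde | COc1c(O)c(C=O)c(OC)c(OC)c1OC | intermediate
5 | (E)-1-methoxy-4-(2-nitroethenyl)benzene | COc1ccc(/C=C/[N+](=O)[O-])cc1 | starting material
6 | 5,6,7,8-tetramethoxy-2-(4-methoxyphenyl)-3-nitrochroman-4-ol (racemic, mixture of diastereomers, configuration not assigned) | COc1ccc(cc1)C1Oc2c(OC)c(OC)c(OC)c(OC)c2C(O)C1[N+](=O)[O-] | intermediate (not isolated)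
7 | rac-5,6,7,8-tetramethoxy-2-(4-methoxyphenyl)-3-nitro-2H-chromene (C2 racemic) | COc1ccc(cc1)C1Oc2c(OC)c(OC)c(OC)c(OC)c2C=C1[N+](=O)[O-] | intermediate
8 | rac-4,5,6,7-tetramethoxy-2-(4-methoxyphenyl)-1a-nitro-1a,7b-dihydro-2H-oxireno[2,3-c]chromene (3,4-epoxide of 7, epoxide oxygen expected anti to the aryl group; one enantiomer drawn) | COc1ccc(cc1)[C@@H]1Oc2c(OC)c(OC)c(OC)c(OC)c2[C@H]2O[C@@]12[N+](=O)[O-] | intermediate (not isolated)
9 | 4-hydroxy-5,6,7,8-tetramethoxy-2-(4-methoxyphenyl)chroman-3-one (racemic, epimers at two enolisable centres) | COc1ccc(cc1)C1Oc2c(OC)c(OC)c(OC)c(OC)c2C(O)C1=O | intermediate (not isolated)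
10 | 3-hydroxy-5,6,7,8-tetramethoxy-2-(4-methoxyphenyl)-4H-chromen-4-one | COc1ccc(-c2oc3c(OC)c(OC)c(OC)c(OC)c3c(=O)c2O)cc1 | intermediate
11 | 3,5-dihydroxy-6,7,8-trimethoxy-2-(4-methoxyphenyl)-4H-chromen-4-one | COc1ccc(-c2oc3c(OC)c(OC)c(OC)c(O)c3c(=O)c2O)cc1 | target

Total step count: 6. Longest linear sequence: 6 steps (1 → 2 → 3 → 4 → 7 → 10 → 11); 5 enters at step 4.

Steps least certain to work

Step 4 (key step). The most likely failure is a stalled or reversed oxa-Michael addition: both partners are electron-rich and the formyl group sits between two ortho oxygens, so base-induced oligomerisation of 5 may outrun ring closure, or the sequence may stop before dehydration. The fallback sets out from 4 and returns at 7. A Petasis-type condensation of 4 with (E)-[2-(4-methoxyphenyl)ethenyl]boronic acid F1 and catalytic Bn2NH (toluene, 90 °C) would transfer the alkenyl group to the iminium carbon. Thermal loss of the amine and 6π-oxa-electrocyclisation of the resulting ortho-quinone methide would give rac-5,6,7,8-tetramethoxy-2-(4-methoxyphenyl)-2H-chromene F2. Radical nitration of the styrene-type C3–H (t-BuONO, TEMPO, 1,4-dioxane, 80 °C) would then give 7.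

Step 3. The most likely failure is reductive loss of bromine in place of C–O coupling, or stalling because the salicylaldehyde phenoxide sequesters copper. The fallback sets out from 2 and returns at 4, bypassing 3. Dakin oxidation of 2 (H2O2, NaOH, 0 °C, N2) would give 3,4,5-trimethoxybenzene-1,2-diol F3. Double O-methylation (Me2SO4, K2CO3, acetone) would give pentamethoxybenzene F4. Ortho-lithiation and formylation (n-BuLi, TMEDA, THF, 0 °C; DMF) would give 2,3,4,5,6-pentamethoxybenzaldehyde F5. Carbonyl-directed removal of one of its two equivalent ortho methyl groups (BCl3, 1.1 equiv, CH2Cl2, −20 °C) would give 4.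

Step 5. The most likely failure is over-oxidation, meaning peroxide cleavage at the enediolate or 1,2-dicarbonyl stage or of the flavonolate itself; incomplete dehydrogenation is the other possibility. The fallback sets out from 7 and returns at 10 without any peroxide. Reductive hydrolysis of the nitroalkene (Fe powder, AcOH, 90 °C; a Nef-type conversion by way of the oxime or enamine) would give rac-5,6,7,8-tetramethoxy-2-(4-methoxyphenyl)chroman-3-one F6. Riley oxidation of its C4 methylene (SeO2, 1,4-dioxane–H2O, 90 °C) would raise C4 to the carbonyl level, and enolisation towards C2 then gives 10.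

Step 6. The most likely failure is loss of a second methyl group (at O6, next to the boron-bound O5, or at O4′), or incomplete cleavage because the 3-hydroxy-4-keto chelate ties up the reagent. The fallback sets out from 4 and returns at 11, bypassing 7 and 10; it moves the demethylation to an early, easily purified stage. Carbonyl-directed cleavage of the second ortho ether of 4 (AlCl3, CH2Cl2, rt) would give 2,6-dihydroxy-3,4,5-trimethoxybenzaldehyde F7, whose two phenols are equivalent by symmetry. The cascade of step 4 with 5 would give rac-6,7,8-trimethoxy-2-(4-methoxyphenyl)-3-nitro-2H-chromen-5-ol F8 whichever hydroxyl reacts. The alkaline H2O2 treatment of step 5 would then lead to 11 directly, through the nitro epoxide rac-4,5,6-trimethoxy-2-(4-methoxyphenyl)-1a-nitro-1a,7b-dihydro-2H-oxireno[2,3-c]chromen-7-ol F9 and the ketol 4,5-dihydroxy-6,7,8-trimethoxy-2-(4-methoxyphenyl)chroman-3-one F10.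

Further compounds

F1 | step 4 | (E)-[2-(4-methoxyphenyl)ethenyl]boronic acid (purchased building block) | COc1ccc(/C=C/B(O)O)cc1
F2 | step 4 | rac-5,6,7,8-tetramethoxy-2-(4-methoxyphenyl)-2H-chromene | COc1ccc(cc1)C1Oc2c(OC)c(OC)c(OC)c(OC)c2C=C1
F3 | step 3 | 3,4,5-trimethoxybenzene-1,2-diol | COc1cc(O)c(O)c(OC)c1OC
F4 | step 3 | pentamethoxybenzene | COc1cc(OC)c(OC)c(OC)c1OC
F5 | step 3 | 2,3,4,5,6-pentamethoxybenzaldehyde | COc1c(OC)c(OC)c(C=O)c(OC)c1OC
F6 | step 5 | rac-5,6,7,8-tetramethoxy-2-(4-methoxyphenyl)chroman-3-one | COc1ccc(cc1)C1Oc2c(OC)c(OC)c(OC)c(OC)c2CC1=O
F7 | step 6 | 2,6-dihydroxy-3,4,5-trimethoxybenzaldehyde | COc1c(O)c(C=O)c(O)c(OC)c1OC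
F8 | step 6 | rac-6,7,8-trimethoxy-2-(4-methoxyphenyl)-3-nitro-2H-chromen-5-ol | COc1ccc(cc1)C1Oc2c(OC)c(OC)c(OC)c(O)c2C=C1[N+](=O)[O-]
F9 | step 6 | rac-4,5,6-trimethoxy-2-(4-methoxyphenyl)-1a-nitro-1a,7b-dihydro-2H-oxireno[2,3-c]chromen-7-ol (epoxide oxygen expected anti to the aryl group; one enantiomer drawn) | COc1ccc(cc1)[C@@H]1Oc2c(OC)c(OC)c(OC)c(O)c2[C@H]2O[C@@]12[N+](=O)[O-]
F10 | step 6 | 4,5-dihydroxy-6,7,8-trimethoxy-2-(4-methoxyphenyl)chroman-3-one (racemic, epimer mixture) | COc1ccc(cc1)C1Oc2c(OC)c(OC)c(OC)c(O)c2C(O)C1=O
A1 | alternative 1 | rac-4-[5-(benzyloxy)-6-(4-methoxyphenyl)-4-oxo-4H-pyran-3-yl]-4-hydroxy-2,3-dimethoxycyclobut-2-en-1-one | COC1=C(OC)C(O)(C1=O)c1coc(-c2ccc(OC)cc2)c(OCc2ccccc2)c1=O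
A2 | alternative 1 | 3-(benzyloxy)-5,8-dihydroxy-6,7-dimethoxy-2-(4-methoxyphenyl)-4H-chromen-4-one | COc1ccc(-c2oc3c(O)c(OC)c(OC)c(O)c3c(=O)c2OCc2ccccc2)cc1
A3 | alternative 2 | 2-iodo-3,4,5,6-tetramethoxyphenol | COc1c(O)c(I)c(OC)c(OC)c1OC
A4 | alternative 2 | 1-ethynyl-4-methoxybenzene | COc1ccc(C#C)cc1
A5 | alternative 2 | 5,6,7,8-tetramethoxy-2-(4-methoxyphenyl)-4H-chromen-4-one | COc1ccc(-c2cc(=O)c3c(OC)c(OC)c(OC)c(OC)c3o2)cc1
A6 | alternative 3 | rac-3,4,5,6-tetramethoxy-2-[1-(4-methoxyphenyl)-2-oxoethoxy]benzaldehyde | COc1ccc(cc1)C(C=O)Oc1c(OC)c(OC)c(OC)c(OC)c1C=O
A7 | alternative 3 | racemic 2,3-trans-3,4-cis-5,6,7,8-tetramethoxy-2-(4-methoxyphenyl)chromane-3,4-diol (one enantiomer drawn) | COc1ccc(cc1)[C@@H]1[C@@H](O)[C@@H](O)c2c(OC)c(OC)c(OC)c(OC)c2O1
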